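**Retrosynthetic overview**
1. Target ⇒ C12 α-methyl aldehyde + 3-methylfuran-2(5H)-one; a vinylogous aldol/elimination builds the Z-ylidene butenolide last.
2. C1–H and C11–C12 ⇒ Z-ethylidene on ring A: reagent-controlled syn-hydroboration, then a one-carbon 1,2-boronate shift; the C9 ester comes from 3-phenylpropanoic acid (acetic acid + benzyl bromide).
3. Ring B allylic alcohol ⇒ spiro enedione ⇒ spiro diketone (Pd dehydrogenation, CBS reduction).
4. Spiro[4.5] core ⇒ 3-(1-hydroxy-2-methylcyclobutyl)cyclohexenone: amine-catalysed vinylogous α-ketol (semipinacol) ring expansion, cyclobutanol → cyclopentanone, which creates C5 and carries C4 by a retentive 1,2-shift.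
5. That cyclobutanol ⇒ 3-iodo-6-methylcyclohexenone (from cyclohexane-1,3-dione) + 2-methylcyclobutanone. Ring order: ring B (six-membered, bought) → cyclobutane → ring A (five-membered, by expansion) → butenolide.

Numbering used for all spiro compounds (target numbering): C1 (side-chain carbon), C2, C3, C4 (CHMe), C5 (spiro), C6 (allylic CH2), C7=C8(Me), C9 (O-bearing), C10; side chain C11 (CHMe), C12 (=CH).

Step 4 is written for whichever pseudoenantiomer of the amine opens the enone face that leads to 5S.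

**Step 1**
Reactants: 1 cyclohexane-1,3-dione
Product: 2 3-iodocyclohex-2-en-1-one
Conditions: PPh3, I2, Et3N, MeCN, rt then reflux
Reagents that add atoms: iodine, II
Why: Deoxyiodination of a vinylogous acid: the enol is O-activated by Ph3PI2 and iodide adds–eliminates at C3 to give the β-iodo enone.

**Step 2**
Reactants: 2 3-iodocyclohex-2-en-1-one
Product: 4 3-iodo-6-methylcyclohex-2-en-1-one (racemic), via lithium dienolate 3 (not isolated)
Conditions: LiN(iPr)2 (LDA), THF, −78 °C; MeI, −78 to −20 °C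
Reagents that add atoms: iodomethane, CI
Why: Kinetic α′-deprotonation gives the cross-conjugated lithium enolate, which is C-methylated (enolate alkylation); the C6 centre made here is racemic and is erased in step 5.

**Step 3**
Reactants: 4 3-iodo-6-methylcyclohex-2-en-1-one; 5 2-methylcyclobutanone (racemic, 3 equiv)
Product: 6 rac-3-[(1R*,2S*)-1-hydroxy-2-methylcyclobutyl]-6-methylcyclohex-2-en-1-one (OH cis to the cyclobutane methyl; both C6 epimers)
Conditions: CrCl2 (4 equiv), NiCl2 (2 mol %), DMF, rt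
Reagents that add atoms: none
Why: Nozaki–Hiyama–Kishi alkenylation: the alkenylchromium made from the C–I bond adds 1,2 to the strained ketone anti to its methyl group and tolerates the enone carbonyl.

**Step 4**
Reactants: 6 rac-3-[(1R*,2S*)-1-hydroxy-2-methylcyclobutyl]-6-methylcyclohex-2-en-1-one
Product: 7 (4S,5S)-4,8-dimethylspiro[4.5]decane-1,9-dione (both C8 epimers)
Conditions: 9-amino-9-deoxy-epi-quinine or 9-amino-9-deoxy-epi-quinidine (20 mol %; the one that furnishes (4S,5S)-7), the matched enantiomer of N-Boc-phenylglycine (40 mol %), CCl4, rt, to about 50 % conversion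
Reagents that add atoms: none
Why: Proposed new method: an amine-catalysed asymmetric vinylogous α-ketol (semipinacol-type) ring expansion run as a kinetic resolution of a racemic cyclobutanol whose migrating carbon is a stereocentre; the primary amine forms the conjugated iminium of the enone and makes C5 electrophilic, the C1–C4 bond of the (1R,2S)-enantiomer lies perpendicular to the iminium plane on the face left open by the catalyst (OH near the vinylic C10–H, ring CH2 near C6) and shifts to C5 with retention at C4 while the carbinol becomes the C1 ketone (about 20 kcal/mol of ring strain released), so the catalyst sets C5 (S) and C4 (S) is carried over, and the mismatched enantiomer is recovered or gives the separable (4R,5S)-dione; the closest known reaction type is the cinchona-primary-amine-catalysed vinylogous α-ketol rearrangement of achiral 3-(1-hydroxycyclobutyl)cyclohex-2-enones, which has not been shown with a stereogenic secondary migrating carbon, with an α′-methyl enone or as a resolution.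

**Step 5**
Reactants: 7 (4S,5S)-4,8-dimethylspiro[4.5]decane-1,9-dione
Product: 8 (4S,5S)-4,8-dimethylspiro[4.5]dec-7-ene-1,9-dione
Conditions: Pd(OCOCF3)2 (5 mol %), DMSO (10 mol %), O2 (1 atm), AcOH, 80 °C
Reagents that add atoms: none
Why: Pd-catalysed aerobic α,β-dehydrogenation (Pd enolate, β-hydride elimination): in ring B only C8–C7 can desaturate because C10 is flanked by quaternary C5, over-oxidation to a phenol is impossible, the hindered cyclopentanone reacts far more slowly, and both C8 epimers give the same enone.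

**Step 6**
Reactants: 8 (4S,5S)-4,8-dimethylspiro[4.5]dec-7-ene-1,9-dione
Product: 9 (4S,5S,9S)-9-hydroxy-4,8-dimethylspiro[4.5]dec-7-en-1-one
Conditions: (R)-2-methyl-CBS-oxazaborolidine (20 mol %), catecholborane (1.2 equiv), toluene, −78 °C
Reagents that add atoms: none
Why: Corey–Bakshi–Shibata reduction: the (R)-oxazaborolidine delivers hydride to the enone carbonyl with the C8 alkenyl arm as the large group, setting C9 (S), while the neopentyl C1 ketone is left at −78 °C.

**Step 7**
Reactants: 9 (4S,5S,9S)-9-hydroxy-4,8-dimethylspiro[4.5]dec-7-en-1-one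
Product: 10 (1Z,4S,5S,9S)-1-ethylidene-4,8-dimethylspiro[4.5]dec-7-en-9-ol
Conditions: EtPPh3Br (3 equiv), KOtBu (3 equiv), THF, rt to 50 °C
Reagents that add atoms: ethyltriphenylphosphonium bromide, CC[P+](c1ccccc1)(c1ccccc1)c1ccccc1.[Br-]
Why: Wittig ethylidenation of a ketone flanked by a quaternary carbon gives, as with 17-keto steroids, the Z-alkene (methyl syn to C5); the free alcohol is carried as its alkoxide.

**Step 8**
Reactants: 11 acetic acid; 12 benzyl bromide
Product: 14 3-phenylpropanoic acid, via dilithium ethenediolate 13 (not isolated)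
Conditions: LiN(iPr)2 (2.1 equiv), THF/HMPA, 0 °C; BnBr, 0 °C to rt; aq HCl
Reagents that add atoms: none
Why: SN2 C-benzylation of the acetic acid dianion (enolate alkylation).

**Step 9**
Reactants: 10 (1Z,4S,5S,9S)-1-ethylidene-4,8-dimethylspiro[4.5]dec-7-en-9-ol; 14 3-phenylpropanoic acid
Product: 15 (1Z,4S,5S,9S)-1-ethylidene-4,8-dimethylspiro[4.5]dec-7-en-9-yl 3-phenylpropanoate
Conditions: DCC, DMAP (cat.), CH2Cl2, 0 °C to rt
Reagents that add atoms: none
Why: Steglich esterification; the C9–O bond is not touched, so C9 stays S.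

**Step 10**
Reactants: 15 (1Z,4S,5S,9S)-1-ethylidene-4,8-dimethylspiro[4.5]dec-7-en-9-yl 3-phenylpropanoate
Product: 18 (1R,4S,5S,9S)-4,8-dimethyl-1-[(1S)-1-(4,4,5,5-tetramethyl-1,3,2-dioxaborolan-2-yl)ethyl]spiro[4.5]dec-7-en-9-yl 3-phenylpropanoate, via isopinocampheyl borane adduct 16 (not isolated), via diethyl boronate 17 (not isolated)
Conditions: IpcBH2 [from (+)-α-pinene] (1.5 equiv), THF/Et2O, −25 °C; CH3CHO (excess), 0 °C to rt; pinacol, rt
Reagents that add atoms: monoisopinocampheylborane, C[C@H]1[C@H](B)C[C@@H]2C[C@H]1C2(C)C; pinacol, CC(C)(O)C(C)(C)O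
Why: Brown asymmetric hydroboration: IpcBH2 adds H and B syn across the Z-alkene from the C10 face (the sense it shows with 1-methylcycloalkenes), boron going to the CH carbon, so C1 (R) and C11 (S) are set together; the acyloxy-deactivated, more hindered ring B alkene and the ester are left, and acetaldehyde then pinacol replace the ligands on boron.

**Step 11**
Reactants: 18 (1R,4S,5S,9S)-4,8-dimethyl-1-[(1S)-1-(4,4,5,5-tetramethyl-1,3,2-dioxaborolan-2-yl)ethyl]spiro[4.5]dec-7-en-9-yl 3-phenylpropanoate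
Product: 20 (1R,4S,5S,9S)-4,8-dimethyl-1-[(2S)-1-oxopropan-2-yl]spiro[4.5]dec-7-en-9-yl 3-phenylpropanoate, via α-chloroboronic ester 19 (not isolated)
Conditions: CH2Cl2, n-BuLi, THF, −100 °C; 18, then ZnCl2, −100 °C to rt; H2O2, pH 7 phosphate buffer, THF, 0 °C
Reagents that add atoms: dichloromethane, ClCCl; hydrogen peroxide, OO
Why: Matteson homologation: LiCHCl2 forms the boronate, whose C11 group undergoes a 1,2-shift from boron to carbon with retention; peroxide oxidation of the α-chloroboronic ester gives a chlorohydrin that collapses to the aldehyde without touching C11.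

**Step 12**
Reactants: 20 (1R,4S,5S,9S)-4,8-dimethyl-1-[(2S)-1-oxopropan-2-yl]spiro[4.5]dec-7-en-9-yl 3-phenylpropanoate; 21 3-methylfuran-2(5H)-one
Product: 24 (1R,4S,5S,9S)-4,8-dimethyl-1-[(2S)-1-[(2Z)-4-methyl-5-oxofuran-2(5H)-ylidene]propan-2-yl]spiro[4.5]dec-7-en-9-yl 3-phenylpropanoate (target), via silyloxyfuran 22 (not isolated), via aldol silyl ether 23 (not isolated)
Conditions: 21, TBSOTf, iPr2NEt, CH2Cl2, 0 °C; 20, −78 °C to rt; DBU, rt
Reagents that add atoms: none
Why: Vinylogous Mukaiyama aldol of the silyloxyfuran at its C5, then DBU-mediated E1cB loss of silanolate, gives the thermodynamically preferred Z-ylidene butenolide; the cold aldol stage avoids epimerisation of C11.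

**Compound list**
1 | cyclohexane-1,3-dione | O=C1CCCC(=O)C1 | starting material
2 | 3-iodocyclohex-2-en-1-one | O=C1C=C(I)CCC1 | intermediate
3 | lithium 5-iodocyclohexa-1,5-dien-1-olate | [Li+].[O-]C1=CCCC(I)=C1 | intermediate (not isolated)
4 | 3-iodo-6-methylcyclohex-2-en-1-one (racemic) | CC1CCC(I)=CC1=O | intermediate
5 | 2-methylcyclobutanone (racemic) | CC1CCC1=O | starting material
6 | rac-3-[(1R*,2S*)-1-hydroxy-2-methylcyclobutyl]-6-methylcyclohex-2-en-1-one (reactive 1R,2S enantiomer drawn; both C6 epimers) | C[C@H]1CC[C@]1(O)C1=CC(=O)C(C)CC1 | intermediate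
7 | (4S,5S)-4,8-dimethylspiro[4.5]decane-1,9-dione (both C8 epimers) | O=C1CC[C@H](C)[C@@]12CCC(C)C(=O)C2 | intermediate
8 | (4S,5S)-4,8-dimethylspiro[4.5]dec-7-ene-1,9-dione | O=C1CC[C@H](C)[C@@]12CC=C(C)C(=O)C2 | intermediate
9 | (4S,5S,9S)-9-hydroxy-4,8-dimethylspiro[4.5]dec-7-en-1-one | O=C1CC[C@H](C)[C@@]12CC=C(C)[C@@H](O)C2 | intermediate
10 | (1Z,4S,5S,9S)-1-ethylidene-4,8-dimethylspiro[4.5]dec-7-en-9-ol | C/C=C1/CC[C@H](C)[C@@]12CC=C(C)[C@@H](O)C2 | intermediate
11 | acetic acid | CC(=O)O | starting material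
12 | benzyl bromide | BrCc1ccccc1 | starting material
13 | dilithium ethene-1,1-diolate | [Li+].[Li+].[O-]C([O-])=C | intermediate (not isolated)
14 | 3-phenylpropanoic acid | OC(=O)CCc1ccccc1 | intermediate
15 | (1Z,4S,5S,9S)-1-ethylidene-4,8-dimethylspiro[4.5]dec-7-en-9-yl 3-phenylpropanoate | C/C=C1/CC[C@H](C)[C@@]12CC=C(C)[C@@H](OC(=O)CCc3ccccc3)C2 | intermediate
16 | isopinocampheyl[(1S)-1-{(1R,4S,5S,9S)-4,8-dimethyl-9-(3-phenylpropanoyloxy)spiro[4.5]dec-7-en-1-yl}ethyl]borane | C[C@H]1[C@H](B[C@@H](C)[C@H]3CC[C@H](C)[C@@]34CC=C(C)[C@@H](OC(=O)CCc5ccccc5)C4)C[C@@H]2C[C@H]1C2(C)C | intermediate (not isolated)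
17 | diethyl [(1S)-1-{(1R,4S,5S,9S)-4,8-dimethyl-9-(3-phenylpropanoyloxy)spiro[4.5]dec-7-en-1-yl}ethyl]boronate | CCOB(OCC)[C@@H](C)[C@H]1CC[C@H](C)[C@@]12CC=C(C)[C@@H](OC(=O)CCc3ccccc3)C2 | intermediate (not isolated)
18 | (1R,4S,5S,9S)-4,8-dimethyl-1-[(1S)-1-(4,4,5,5-tetramethyl-1,3,2-dioxaborolan-2-yl)ethyl]spiro[4.5]dec-7-en-9-yl 3-phenylpropanoate | CC1(C)OB(OC1(C)C)[C@@H](C)[C@H]1CC[C@H](C)[C@@]12CC=C(C)[C@@H](OC(=O)CCc3ccccc3)C2 | intermediate
19 | (1R,4S,5S,9S)-1-[(2S)-1-chloro-1-(4,4,5,5-tetramethyl-1,3,2-dioxaborolan-2-yl)propan-2-yl]-4,8-dimethylspiro[4.5]dec-7-en-9-yl 3-phenylpropanoate (both CHCl epimers) | CC1(C)OB(OC1(C)C)C(Cl)[C@@H](C)[C@H]1CC[C@H](C)[C@@]12CC=C(C)[C@@H](OC(=O)CCc3ccccc3)C2 | intermediate (not isolated)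
20 | (1R,4S,5S,9S)-4,8-dimethyl-1-[(2S)-1-oxopropan-2-yl]spiro[4.5]dec-7-en-9-yl 3-phenylpropanoate | O=C[C@@H](C)[C@H]1CC[C@H](C)[C@@]12CC=C(C)[C@@H](OC(=O)CCc3ccccc3)C2 | intermediate
21 | 3-methylfuran-2(5H)-one | CC1=CCOC1=O | starting material
22 | 2-(tert-butyldimethylsilyloxy)-3-methylfuran | Cc1ccoc1O[Si](C)(C)C(C)(C)C | intermediate (not isolated)
23 | (1R,4S,5S,9S)-1-[(2S)-1-(tert-butyldimethylsilyloxy)-1-(4-methyl-5-oxo-2,5-dihydrofuran-2-yl)propan-2-yl]-4,8-dimethylspiro[4.5]dec-7-en-9-yl 3-phenylpropanoate (mixture at the two new centres) | CC1=CC(OC1=O)C(O[Si](C)(C)C(C)(C)C)[C@@H](C)[C@H]1CC[C@H](C)[C@@]12CC=C(C)[C@@H](OC(=O)CCc3ccccc3)C2 | intermediate (not isolated)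
24 | (1R,4S,5S,9S)-4,8-dimethyl-1-[(2S)-1-[(2Z)-4-methyl-5-oxofuran-2(5H)-ylidene]propan-2-yl]spiro[4.5]dec-7-en-9-yl 3-phenylpropanoate | CC1=C/C(=C/[C@@H](C)[C@H]2CC[C@H](C)[C@@]23CC=C(C)[C@@H](OC(=O)CCc2ccccc2)C3)OC1=O | target

**Step count**
Total: 12 steps. Longest linear sequence: 11 steps (steps 1–7 and 9–12); step 8 is a one-step side branch.

**Three steps most likely to fail**

Step 3 (an alkenylchromium adding to a ketone may be slow or low-yielding). The fallback sets out from 4 and comes back at 6. Compound 4 is masked with 1,2-bis(trimethylsilyloxy)ethane and catalytic TMSOTf (CH2Cl2, −78 °C) as 7-iodo-10-methyl-1,4-dioxaspiro[4.5]dec-6-ene F1. Iodine–lithium exchange (t-BuLi, THF, −78 °C) and addition of 5 give rac-(1R*,2S*)-2-methyl-1-(10-methyl-1,4-dioxaspiro[4.5]dec-6-en-7-yl)cyclobutan-1-ol F2. Aqueous oxalic acid then unmasks the enone to give 6 (β-acyl vinyl anion equivalent in place of the chromium reagent).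

Step 4 (the proposed new step; as a resolution its yield cannot exceed 50 %, and the selectivity between the two cyclobutanol enantiomers is untested). The fallback uses known chemistry, sets out from 6 and comes back at 9. Racemic 6 is rearranged with p-TsOH·H2O (toluene, 60 °C; Brønsted-acid vinylogous semipinacol ring expansion under substrate control) to rac-(4S*,5S*)-4,8-dimethylspiro[4.5]decane-1,9-dione F3. Dehydrogenation as in step 5 gives rac-(4S*,5S*)-4,8-dimethylspiro[4.5]dec-7-ene-1,9-dione F4. The reagent-controlled CBS reduction of step 6 then turns the two enantiomers into two diastereomeric 9S alcohols, 9 and (4R,5R,9S)-9-hydroxy-4,8-dimethylspiro[4.5]dec-7-en-1-one F5, which are separated by chromatography; 9 continues.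

Step 10 (face selectivity of the hydroboration: IpcBH2 has only moderate intrinsic selectivity with trialkyl-substituted alkenes and may prefer the C6 face). The fallback sets out from 15, comes back at 20, and uses the C6 face instead.
- Shi epoxidation (fructose-derived ketone, KHSO5, K2CO3, MeCN/dimethoxymethane, 0 °C) gives (1S,4S,5S,9S,11R)-1,11-epoxy-1-ethyl-4,8-dimethylspiro[4.5]dec-7-en-9-yl 3-phenylpropanoate F6, with the oxirane oxygen on the C6 face.
- BF3·OEt2 (CH2Cl2, −78 °C) triggers a Meinwald rearrangement in which the C11 hydride shifts to C1 anti to the leaving oxygen. This gives (1S,4S,5S,9S)-1-acetyl-4,8-dimethylspiro[4.5]dec-7-en-9-yl 3-phenylpropanoate F7, with C1–H on the C10 face.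
- Methylenation with Ph3P=CH2 gives (1R,4S,5S,9S)-4,8-dimethyl-1-(prop-1-en-2-yl)spiro[4.5]dec-7-en-9-yl 3-phenylpropanoate F8.
- 9-BBN followed by buffered H2O2 gives (1R,4S,5S,9S)-1-[(2S)-1-hydroxypropan-2-yl]-4,8-dimethylspiro[4.5]dec-7-en-9-yl 3-phenylpropanoate F9. The C11 selectivity of this hydroboration is substrate-controlled and would need checking.
- Dess–Martin oxidation returns 20.

**Further compounds**
F1 | step 3 | 7-iodo-10-methyl-1,4-dioxaspiro[4.5]dec-6-ene (racemic) | CC1CCC(I)=CC12OCCO2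
F2 | step 3 | rac-(1R*,2S*)-2-methyl-1-(10-methyl-1,4-dioxaspiro[4.5]dec-6-en-7-yl)cyclobutan-1-ol | C[C@H]1CC[C@]1(O)C1=CC2(OCCO2)C(C)CC1
F3 | step 4 | rac-(4S*,5S*)-4,8-dimethylspiro[4.5]decane-1,9-dione | O=C1CC[C@H](C)[C@@]12CCC(C)C(=O)C2
F4 | step 4 | rac-(4S*,5S*)-4,8-dimethylspiro[4.5]dec-7-ene-1,9-dione | O=C1CC[C@H](C)[C@@]12CC=C(C)C(=O)C2
F5 | step 4 | (4R,5R,9S)-9-hydroxy-4,8-dimethylspiro[4.5]dec-7-en-1-one | O=C1CC[C@@H](C)[C@]12CC=C(C)[C@@H](O)C2
F6 | step 10 | (1S,4S,5S,9S,11R)-1,11-epoxy-1-ethyl-4,8-dimethylspiro[4.5]dec-7-en-9-yl 3-phenylpropanoate | C[C@H]1O[C@]12CC[C@H](C)[C@@]23CC=C(C)[C@@H](OC(=O)CCc4ccccc4)C3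
F7 | step 10 | (1S,4S,5S,9S)-1-acetyl-4,8-dimethylspiro[4.5]dec-7-en-9-yl 3-phenylpropanoate | CC(=O)[C@H]1CC[C@H](C)[C@@]12CC=C(C)[C@@H](OC(=O)CCc3ccccc3)C2
F8 | step 10 | (1R,4S,5S,9S)-4,8-dimethyl-1-(prop-1-en-2-yl)spiro[4.5]dec-7-en-9-yl 3-phenylpropanoate | CC(=C)[C@H]1CC[C@H](C)[C@@]12CC=C(C)[C@@H](OC(=O)CCc3ccccc3)C2
F9 | step 10 | (1R,4S,5S,9S)-1-[(2S)-1-hydroxypropan-2-yl]-4,8-dimethylspiro[4.5]dec-7-en-9-yl 3-phenylpropanoate | OC[C@@H](C)[C@H]1CC[C@H](C)[C@@]12CC=C(C)[C@@H](OC(=O)CCc3ccccc3)C2
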